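How far has the starting material reacted when the feed ends, and how acid is the flask by then?

| flask | starting material | acid | protic impurity | remark | time |
|---|---|---|---|---|---|
| summer | 0.025 M (fed, over 30 min) | 0.50 mM | 0.050 M | run made earlier |  |
| autumn | 0.038 M (fed, over 30 min) | 0.50 mM | 0.050 M | run made earlier |  |
| midnight | 0.050 M (fed, over 30 min) | 0.50 mM | 0.10 M | run made earlier |  |
| flask | 0.050 M (fed, over 30 min) | 0.500 mM | 0.0500 M |  | 30 min |

| run | time / min | starting material / % | target / % |
|---|---|---|---|
| summer | 3.00 | 7.0 | 0 |
| summer | 6.00 | 9.5 | 2.2 |
| summer | 10.0 | 11.7 | 3.8 |
| summer | 12.0 | 13.8 | 3.9 |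
| summer | 15.0 | 12.6 | 3.6 |
| summer | 20.0 | 15.6 | 6.5 |
| autumn | 1.33 | 3.6 | 0.8 |
| autumn | 4.00 | 8.6 | 0.5 |
| autumn | 6.00 | 11.8 | 0 |
| autumn | 10.0 | 13.8 | 2.2 |
| autumn | 15.0 | 15.8 | 3.9 |
| autumn | 20.0 | 14.2 | 8.0 |
| midnight | 1.33 | 1.4 | 0.3 |
| midnight | 2.50 | 5.5 | 0.4 |
| midnight | 5.00 | 6.8 | 2.0 |
| midnight | 10.0 | 7.0 | 0.5 |
| midnight | 20.0 | 9.9 | 2.1 |

(readings scatter by 1 percentage point)

1. part of the starting material that has reacted at 30 min
2. pH of the solution at 30 min

- acid is the free proton; pH is minus the decimal logarithm of its molar concentration
- candidate steps: starting material + acid -> weak acid + acid + target; weak acid <-> conjugate base + acid; starting material -> weak acid + target; starting material + protic impurity -> quenched substrate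
- percentages count the whole charge, also what has not yet gone in

You can reckon the first answer by hand if you measure the flask by its equivalents of protic impurity, the impurity charge divided by the charge of starting material, which here is 1.00, so this flask stands on the symmetric point of equal charges. The first rung of the ladder is the loss of starting material. In the autumn run the reading levels near 15.8% of the charge, and a level share, a quasi-steady state, means that inflow equals loss, so the loss time is that share times the dosing time, 4.74 min. The midnight run, with twice the impurity, reads 7.0% and 9.9%, which gives 2.54 min, about half the autumn time, so the loss appears to go with the impurity, although these two runs differ in their charge of starting material as well. The dosing time of 30 min is the next rung, and because it is longer, a standing share forms early in the feed. Target is slower still: 8.0% at 20.0 min in the autumn run means a target time near 39.5 min, so in the autumn run quenching takes more of what reacts than target does. Equivalents times dosing time, 30.0 min, is when the feed has delivered as much as the impurity charged, so in this flask the impurity sinks throughout the feed and the loss time lengthens. My own reckoning therefore gives a mark rather than a value: with the autumn share standing, 84.2% reacted, and somewhat less in this flask.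

The forecast says 77% and pH 3, on the ground that “the impurity equals the charge”, and it lies under that mark.

The flask gives 77.1% and pH 3.30.

    starting material + acid → weak acid + acid + target (k = 51.0 M⁻¹ min⁻¹)
    weak acid ⇌ conjugate base + acid, settled at all times (K = 4.00 × 10⁻⁷ M)
    starting material → weak acid + target (k = 0.00500 min⁻¹)
    starting material + protic impurity → quenched substrate (k = 4.70 M⁻¹ min⁻¹)

At 30.0 min the flask keeps 36% of its impurity, which is 0.0181 M, and ends 7.1 percentage points under the mark. Impurity charges of 0.0405 M or 0.0629 M move the answer by 5 points. The neighbour holds 0.013 M of starting material, and there the protic impurity stands at 3.85 equivalents, so the same reckoning puts it near the mark of 84.2%. It keeps 81% of its impurity and reaches 85.3%, with 14.7% of its starting material still standing.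

The numbers in the tables are calculated with constants of no real substance.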